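(The numbers in the tables come from a simulation from invented constants.)

The target appears behind intermediate A in the south-east run, reading 2.8% against 18.2% at 50.0 min. This reckoning takes the peak of intermediate A as the moment when outflow toward target catches up with inflow from coupling.

| flask | substrate | coupling partner | second reagent | solid third reagent | capture agent | remark | time |
|---|---|---|---|---|---|---|---|
| south-east | 40 mM | 16 mM | 80 mM | 12 mM | 0.40 mM | run made earlier |  |
| flask | 20 mM | 16.0 mM | 80.0 mM | 12.0 mM | 0.400 mM |  | 4.0 h |

south-east run (percent of the substrate charged)

| time / min | intermediate A / % | target / % | substrate / % |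
|---|---|---|---|
| 4.00 | 1.7 | 1.8 | 96.5 |
| 8.00 | 5.3 | 0 | 95.1 |
| 20.0 | 8.5 | 0 | 85.4 |
| 50.0 | 18.2 | 2.8 | 72.7 |

(standard deviation of a reading: 1 percentage point)

- at the start none of the solid third reagent is in solution

- the moment within 4.0 h at which there is most intermediate A
- the amount of intermediate A, in percent of the substrate charged, at that time

The last south-east reading gives two constants, each by replacing a curve with its mean. Counting intermediate A and target together puts the coupling made in the south-east run at

x = 8.40 mM

so, with mean substrate 34.5 mM and mean coupling partner 11.8 mM,

k_c = x / (t · mean c(substrate) · mean c(coupling partner)) = 0.412 /M/min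

In the south-east run intermediate A rises roughly linearly from zero, so its mean is taken as half the reading. This gives the drain constant, the fraction of intermediate A passing toward target each minute, a pseudo-first-order constant:

k_d = target / (mean intermediate A · t) = 0.00615 /min

It rests on a reading of 2.8% with a scatter of 1 percentage point.

In the first instants the flask holds no intermediate A, so outflow is zero and inflow is 0.132 mM/min. In the flask the coupling partner is the limiting reagent of the coupling, at 16.0 mM against 20 mM of substrate. By 2.00 h the integrated second-order law has coupling at 8.36 mM, so inflow decays at a mean

k_f = k_c · (c(substrate) + c(coupling partner) − x) = 0.0114 /min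

This reckoning puts the peak where inflow equals k_d · c(intermediate A):

t = ln(k_f / k_d) / (k_f − k_d) = 1.96 h

amount = inflow at t / (k_d · c(substrate charged)) = 28.1%

The forecast, by “Balancing formation against this drain”, gave 1.5 h and 30%, a time earlier than this reckoning and an amount above it.

The flask peaks at 2.17 h with 26.8% of intermediate A.

    substrate + coupling partner → intermediate A (k = 0.460 /M/min)
    second reagent + intermediate A → intermediate B (k = 0.0760 /M/min)
    third reagent + intermediate B → target (k = 20.0 /M/min)
    substrate + second reagent → side product (k = 0.0120 /M/min)
    solid third reagent ⇌ third reagent, rate k5*(cs5 - [third reagent]) while solid is left; crystals form when [third reagent] > cs5 (solubility = 7.30 mM, k = 0.00950 /min)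
    intermediate A + capture agent → trapped intermediate (k = 8.10 /M/min)
    2 substrate → self-condensation product (k = 0.00260 /M/min)

Target stands at 13.1% at that peak. From 2.00 h to 4.00 h, k_d on the mean of 26.8% and 22.8% of intermediate A gives 18.3% of new target, and target in the flask gains 18 points. In the neighbour with 5.0 mM of substrate, the end state gives inflow 0.00451 mM/min against drain 0.00831 mM/min, and its end value of 27.0% lies below its best of 31.3%.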